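**Retrosynthetic overview**

1. Feature: on the cyclopentane ring C8 and C12 are neighbouring carbons that each carry a CH2-linked chain, C7 lies cis to O9, and C12–C13–C14–C15(=O) is what remains when a ring radical adds to a vinyl ketone.
2. C7–C8 and C12–C13 are cut together: a bromoacetal tethered through O9 of a cis-4-silyloxycyclopent-2-en-1-ol cyclises (C7 radical onto C8) and the C12 radical is caught by oct-1-en-3-one; the only ring formed is a temporary tetrahydrofuran acetal (O9–C6–C7–C8–C9) on the preformed cyclopentene.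
3. The acetal is later opened to the C6 lactol, and the Z C5=C6 bond comes from a Wittig reaction with the C1–C5 carboxy ylide.
4. C15 is parked as a silyl ether for the Wittig step; O9 is then masked as a THP acetal so that C11 and C15 are oxidised together, and O9 is released last under mild acid.
5. The C11 silyl ether is TBDPS in place of TBS so that it survives the acetal hydrolysis and does not migrate to O9 under the basic Wittig conditions; C15, the acetal carbon and the THP carbon are carried as mixtures because each is erased before the target.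

Key step: step 4

**Route**

Step 1
Reactants: 1 (1R,4S)-cis-4-acetoxycyclopent-2-en-1-ol
Product: 2 (1S,4R)-4-(tert-butyldiphenylsilyloxy)cyclopent-2-en-1-yl acetate
Conditions: TBDPSCl, imidazole, DMF, 0 °C → rt
Reagents that add atoms: tert-butyl(chloro)diphenylsilane, CC(C)(C)[Si](Cl)(c1ccccc1)c1ccccc1
Why: Imidazole-promoted silyl ether formation at the only free hydroxyl (the future O11); no stereocentre is touched and the allylic acetate is inert.

Step 2
Reactants: 2 (1S,4R)-4-(tert-butyldiphenylsilyloxy)cyclopent-2-en-1-yl acetate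
Product: 3 (1S,4R)-4-(tert-butyldiphenylsilyloxy)cyclopent-2-en-1-ol
Conditions: K2CO3 (0.2 equiv), MeOH, 0 °C → rt
Reagents that add atoms: none
Why: Base-catalysed transesterification (methanolysis) of the acetate frees the hydroxyl that becomes O9 without affecting the TBDPS ether or either stereocentre.

Step 3
Reactants: 3 (1S,4R)-4-(tert-butyldiphenylsilyloxy)cyclopent-2-en-1-ol; 4 ethyl vinyl ether
Product: 5 tert-butyl{[(1R,4S)-4-(2-bromo-1-ethoxyethoxy)cyclopent-2-en-1-yl]oxy}diphenylsilane (acetal carbon as a mixture)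
Conditions: NBS (1.2 equiv), 4 (3 equiv), CH2Cl2, −40 °C → 0 °C
Reagents that add atoms: N-bromosuccinimide, O=C1CCC(=O)N1Br
Why: Bromoalkoxylation of the enol ether (haloacetalisation): NBS brominates the electron-rich vinyl ether and alcohol 3 captures the α-bromo oxocarbenium ion, attaching the tether through O9 with C9 and C11 unchanged.

Step 4
Reactants: 5 tert-butyl{[(1R,4S)-4-(2-bromo-1-ethoxyethoxy)cyclopent-2-en-1-yl]oxy}diphenylsilane; 6 oct-1-en-3-one
Product: 8 1-[(3aR,4R,5R,6aS)-5-(tert-butyldiphenylsilyloxy)-2-ethoxyhexahydro-2H-cyclopenta[b]furan-4-yl]octan-3-one (acetal carbon as a mixture), via bicyclic C12 radical 7 (not isolated)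
Conditions: Bu3SnH (1.3 equiv, syringe pump over 6 h), AIBN (0.1 equiv), 6 (6 equiv), PhH, 80 °C
Reagents that add atoms: none
Why: Bu3Sn• abstracts bromine from 5 and the C7 radical closes by 5-exo-trig attack on C8 of the cyclopentene to give the secondary C12 radical 7, which adds to the unsubstituted terminus of 6 (Giese addition); the α-keto radical so formed is quenched by Bu3SnH, returning Bu3Sn• to the chain. The closest known reaction type is the Ueno–Stork haloacetal cyclisation run in tandem with intermolecular trapping of the cyclised radical by an electron-poor alkene. The one ring closed is the tetrahydrofuran acetal (O9–C6–C7–C8–C9), formed in the 5-exo-trig mode and necessarily cis-fused to the cyclopentane. C8 is set by the tether, which can deliver C7 only to the face bearing O9; C12 is set by approach of 6 to the convex face, anti to the new ring and to the C11 silyloxy group, so the chain ends trans to C7 and to O11. The step needs C–C bond formation at C12 to outrun hydrogen transfer from tin and needs the adduct radical not to telomerise: slow addition keeps the stannane concentration low, the excess of 6 raises the trapping rate, and polarity matching (nucleophilic alkyl radical with the enone, electrophilic α-keto radical with the stannane) steers each radical to its partner. Reduction of the C7 radical before cyclisation is not expected because the 5-exo closure onto the ring alkene is fast.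

Step 5
Reactants: 8 1-[(3aR,4R,5R,6aS)-5-(tert-butyldiphenylsilyloxy)-2-ethoxyhexahydro-2H-cyclopenta[b]furan-4-yl]octan-3-one
Product: 9 1-[(3aR,4R,5R,6aS)-5-(tert-butyldiphenylsilyloxy)-2-ethoxyhexahydro-2H-cyclopenta[b]furan-4-yl]octan-3-ol (C15 epimers)
Conditions: NaBH4, MeOH, 0 °C
Reagents that add atoms: none
Why: Borohydride reduction of the dialkyl ketone masks C15 against the ylide of step 8; the C15 centre forms as a mixture that is erased by reoxidation in step 11, and the acetal and silyl ether are inert.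

Step 6
Reactants: 9 1-[(3aR,4R,5R,6aS)-5-(tert-butyldiphenylsilyloxy)-2-ethoxyhexahydro-2H-cyclopenta[b]furan-4-yl]octan-3-ol
Product: 10 (3aR,4R,5R,6aS)-5-(tert-butyldiphenylsilyloxy)-4-[3-(tert-butyldiphenylsilyloxy)octyl]-2-ethoxyhexahydro-2H-cyclopenta[b]furan (bicyclic ethyl acetal with O11 and O15 both as TBDPS ethers)
Conditions: TBDPSCl, imidazole, DMAP (cat.), DMF, rt
Reagents that add atoms: tert-butyl(chloro)diphenylsilane, CC(C)(C)[Si](Cl)(c1ccccc1)c1ccccc1
Why: Silyl ether formation at the unhindered secondary C15 hydroxyl gives both future ketone oxygens the same acid-stable, fluoride-labile group.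

Step 7
Reactants: 10 bicyclic ethyl acetal with O11 and O15 as TBDPS ethers
Product: 11 (3aR,4R,5R,6aS)-5-(tert-butyldiphenylsilyloxy)-4-[3-(tert-butyldiphenylsilyloxy)octyl]hexahydro-2H-cyclopenta[b]furan-2-ol (lactol, anomer mixture)
Conditions: 1 M aq. HCl/THF (1:4), rt
Reagents that add atoms: water, O
Why: Acid-catalysed acetal hydrolysis through the five-membered oxocarbenium ion, which a 2-alkoxytetrahydrofuran undergoes under conditions much milder than those that cleave secondary TBDPS ethers; no ring stereocentre is involved.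

Step 8
Reactants: 11 lactol; 12 (4-carboxybutyl)triphenylphosphonium bromide
Product: 14 (5Z)-11α,15-bis(tert-butyldiphenylsilyloxy)-9α-hydroxyprost-5-enoic acid (C15 epimers), via carboxylate ylide 13 (not isolated)
Conditions: 12 (3 equiv), KOtBu (6 equiv), THF, 0 °C; then 11, 0 °C → rt; aq. KHSO4 to pH 4
Reagents that add atoms: none
Why: Wittig olefination of the lactol through its open hydroxy aldehyde form with a non-stabilised ylide under lithium-free conditions should give the Z C5=C6 alkene by kinetically controlled cis-oxaphosphetane formation, and the bulky TBDPS group is not expected to migrate from O11 to the O9 alkoxide.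

Step 9
Reactants: 14 (5Z)-11α,15-bis(tert-butyldiphenylsilyloxy)-9α-hydroxyprost-5-enoic acid
Product: 16 (5Z)-11α,15-bis(tert-butyldiphenylsilyloxy)-9α-(tetrahydropyran-2-yloxy)prost-5-enoic acid, via tetrahydropyranyl ester 15 (not isolated)
Conditions: 3,4-dihydro-2H-pyran (4 equiv), PPTS (cat.), CH2Cl2, rt; then 0.5 M aq. KOH, THF, 0 °C; aq. KHSO4 to pH 5
Reagents that add atoms: 3,4-dihydro-2H-pyran, C1=COCCC1; potassium hydroxide, [K+].[OH-]
Why: Acid-catalysed addition of the C9 hydroxyl to dihydropyran (THP acetal formation) also turns the carboxyl group into its THP ester, which as an acylal is saponified by dilute hydroxide at 0 °C while the THP ether and the TBDPS ethers stay intact.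

Step 10
Reactants: 16 (5Z)-11α,15-bis(tert-butyldiphenylsilyloxy)-9α-(tetrahydropyran-2-yloxy)prost-5-enoic acid
Product: 17 (5Z)-11α,15-dihydroxy-9α-(tetrahydropyran-2-yloxy)prost-5-enoic acid (C15 epimers)
Conditions: Bu4NF (6 equiv), THF, rt → 45 °C
Reagents that add atoms: none
Why: Fluoride-induced desilylation driven by Si–F bond formation removes both TBDPS groups, while the THP acetal, the Z alkene and the carboxylate are stable to Bu4NF.

Step 11
Reactants: 17 (5Z)-11α,15-dihydroxy-9α-(tetrahydropyran-2-yloxy)prost-5-enoic acid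
Product: 18 (5Z)-11,15-dioxo-9α-(tetrahydropyran-2-yloxy)prost-5-enoic acid
Conditions: Dess–Martin periodinane (3 equiv), CH2Cl2, 0 °C → rt
Reagents that add atoms: none
Why: Dess–Martin oxidation of both secondary alcohols under non-basic conditions, so the β-alkoxy ketone formed at C11 should not eliminate O9, and C12, already trans to the C8 chain, is not at risk of epimerisation.

Step 12
Reactants: 18 (5Z)-11,15-dioxo-9α-(tetrahydropyran-2-yloxy)prost-5-enoic acid
Product: 19 13,14-dihydro-15-keto-PGD2, (5Z)-9α-hydroxy-11,15-dioxoprost-5-enoic acid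
Conditions: AcOH/THF/H2O (4:2:1), 35–40 °C
Reagents that add atoms: none
Why: Mildly acidic hydrolysis of the THP acetal, the usual last step for base-sensitive β-hydroxy cyclopentanones, should release the C9 hydroxyl without base-induced elimination and leave C8, C9, C12 and the Z alkene untouched.

**Compound list**

1 | (1R,4S)-cis-4-acetoxycyclopent-2-en-1-ol | CC(=O)O[C@H]1C[C@@H](O)C=C1 | starting material
2 | (1S,4R)-4-(tert-butyldiphenylsilyloxy)cyclopent-2-en-1-yl acetate | CC(=O)O[C@H]1C[C@@H](O[Si](c2ccccc2)(c2ccccc2)C(C)(C)C)C=C1 | intermediate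
3 | (1S,4R)-4-(tert-butyldiphenylsilyloxy)cyclopent-2-en-1-ol | O[C@H]1C[C@@H](O[Si](c2ccccc2)(c2ccccc2)C(C)(C)C)C=C1 | intermediate
4 | ethyl vinyl ether | CCOC=C | starting material
5 | tert-butyl{[(1R,4S)-4-(2-bromo-1-ethoxyethoxy)cyclopent-2-en-1-yl]oxy}diphenylsilane (bromoacetal, acetal carbon as a mixture) | CCOC(CBr)O[C@H]1C[C@@H](O[Si](c2ccccc2)(c2ccccc2)C(C)(C)C)C=C1 | intermediate
6 | oct-1-en-3-one | CCCCCC(=O)C=C | starting material
7 | cis-fused 2-ethoxy-5-(tert-butyldiphenylsilyloxy)hexahydro-2H-cyclopenta[b]furan-4-yl radical (radical at C12, C7 and O9 cis) | [CH]1[C@H](O[Si](c3ccccc3)(c3ccccc3)C(C)(C)C)C[C@@H]2OC(OCC)C[C@H]12 | intermediate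
8 | 1-[(3aR,4R,5R,6aS)-5-(tert-butyldiphenylsilyloxy)-2-ethoxyhexahydro-2H-cyclopenta[b]furan-4-yl]octan-3-one (acetal carbon as a mixture) | CCCCCC(=O)CC[C@H]1[C@H](O[Si](c3ccccc3)(c3ccccc3)C(C)(C)C)C[C@@H]2OC(OCC)C[C@H]12 | intermediate
9 | 1-[(3aR,4R,5R,6aS)-5-(tert-butyldiphenylsilyloxy)-2-ethoxyhexahydro-2H-cyclopenta[b]furan-4-yl]octan-3-ol (C15 epimers) | CCCCCC(O)CC[C@H]1[C@H](O[Si](c3ccccc3)(c3ccccc3)C(C)(C)C)C[C@@H]2OC(OCC)C[C@H]12 | intermediate
10 | (3aR,4R,5R,6aS)-5-(tert-butyldiphenylsilyloxy)-4-[3-(tert-butyldiphenylsilyloxy)octyl]-2-ethoxyhexahydro-2H-cyclopenta[b]furan | CCCCCC(O[Si](c3ccccc3)(c3ccccc3)C(C)(C)C)CC[C@H]1[C@H](O[Si](c3ccccc3)(c3ccccc3)C(C)(C)C)C[C@@H]2OC(OCC)C[C@H]12 | intermediate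
11 | (3aR,4R,5R,6aS)-5-(tert-butyldiphenylsilyloxy)-4-[3-(tert-butyldiphenylsilyloxy)octyl]hexahydro-2H-cyclopenta[b]furan-2-ol (lactol) | CCCCCC(O[Si](c3ccccc3)(c3ccccc3)C(C)(C)C)CC[C@H]1[C@H](O[Si](c3ccccc3)(c3ccccc3)C(C)(C)C)C[C@@H]2OC(O)C[C@H]12 | intermediate
12 | (4-carboxybutyl)triphenylphosphonium bromide | OC(=O)CCCC[P+](c1ccccc1)(c1ccccc1)c1ccccc1.[Br-] | starting material
13 | potassium 5-(triphenyl-λ5-phosphanylidene)pentanoate (carboxylate ylide) | [K+].[O-]C(=O)CCCC=P(c1ccccc1)(c1ccccc1)c1ccccc1 | intermediate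
14 | (5Z)-11α,15-bis(tert-butyldiphenylsilyloxy)-9α-hydroxyprost-5-enoic acid (C15 epimers) | CCCCCC(O[Si](c2ccccc2)(c2ccccc2)C(C)(C)C)CC[C@H]1[C@H](O[Si](c2ccccc2)(c2ccccc2)C(C)(C)C)C[C@H](O)[C@@H]1C/C=C\CCCC(=O)O | intermediate
15 | tetrahydropyran-2-yl (5Z)-11α,15-bis(tert-butyldiphenylsilyloxy)-9α-(tetrahydropyran-2-yloxy)prost-5-enoate | CCCCCC(O[Si](c2ccccc2)(c2ccccc2)C(C)(C)C)CC[C@H]1[C@H](O[Si](c2ccccc2)(c2ccccc2)C(C)(C)C)C[C@H](OC2CCCCO2)[C@@H]1C/C=C\CCCC(=O)OC1CCCCO1 | intermediate
16 | (5Z)-11α,15-bis(tert-butyldiphenylsilyloxy)-9α-(tetrahydropyran-2-yloxy)prost-5-enoic acid | CCCCCC(O[Si](c2ccccc2)(c2ccccc2)C(C)(C)C)CC[C@H]1[C@H](O[Si](c2ccccc2)(c2ccccc2)C(C)(C)C)C[C@H](OC2CCCCO2)[C@@H]1C/C=C\CCCC(=O)O | intermediate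
17 | (5Z)-11α,15-dihydroxy-9α-(tetrahydropyran-2-yloxy)prost-5-enoic acid (C15 epimers) | CCCCCC(O)CC[C@H]1[C@H](O)C[C@H](OC2CCCCO2)[C@@H]1C/C=C\CCCC(=O)O | intermediate
18 | (5Z)-11,15-dioxo-9α-(tetrahydropyran-2-yloxy)prost-5-enoic acid | CCCCCC(=O)CC[C@H]1C(=O)C[C@H](OC2CCCCO2)[C@@H]1C/C=C\CCCC(=O)O | intermediate
19 | 13,14-dihydro-15-keto-PGD2, (5Z)-9α-hydroxy-11,15-dioxoprost-5-enoic acid | CCCCCC(=O)CC[C@H]1C(=O)C[C@H](O)[C@@H]1C/C=C\CCCC(=O)O | target

**Totals**

Total step count: 12. Longest linear sequence: 12 steps (1 → 19).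

**Steps most likely to fail**

Step 4. Hydrogen transfer from the stannane to the C12 radical may outrun C–C bond formation, or the adduct radical may add to further enone (telomerisation). The fallback changes the trap to one that needs no hydrogen donor and builds the chain in stages. Bromoacetal 5 would be heated with CH2=CHCH2SnBu3 and AIBN in benzene at 80 °C (the same 5-exo cyclisation through radical 7, then Keck radical allylation with loss of Bu3Sn•), which should give (3aR,4R,5R,6aS)-4-allyl-5-(tert-butyldiphenylsilyloxy)-2-ethoxyhexahydro-2H-cyclopenta[b]furan F1 with the same facial control at C12. Hydroboration with 9-BBN in THF followed by NaOH/H2O2 should give the 3-hydroxypropyl compound F2, and Dess–Martin oxidation the aldehyde 3-[(3aR,4R,5R,6aS)-5-(tert-butyldiphenylsilyloxy)-2-ethoxyhexahydro-2H-cyclopenta[b]furan-4-yl]propanal F3. Addition of n-C5H11MgBr in THF at −78 °C would then give alcohol 9, where the route is rejoined.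

Step 12. Acid-promoted loss of water across C9–C10 (giving the cyclopentenone) or aldol closure of the C11/C15 1,5-diketone may accompany the acetal cleavage. The fallback masks O9 with a group removed at neutral pH by a transition metal. Hydroxy acid 14 would be treated with allyl chloroformate, Et3N and cat. DMAP in CH2Cl2 (0 °C → rt), which should carbonate the C9 hydroxyl and esterify the carboxyl group in the same operation, giving allyl (5Z)-9α-(allyloxycarbonyloxy)-11α,15-bis(tert-butyldiphenylsilyloxy)prost-5-enoate F4. Desilylation with Bu4NF buffered by AcOH in THF should give allyl (5Z)-9α-(allyloxycarbonyloxy)-11α,15-dihydroxyprost-5-enoate F5, and Dess–Martin oxidation allyl (5Z)-9α-(allyloxycarbonyloxy)-11,15-dioxoprost-5-enoate F6. Pd(PPh3)4 (zerovalent palladium, cat.) with dimedone as allyl acceptor in THF at rt would cleave both allyl groups, the carbonate losing CO2, and deliver 19 directly.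

Step 9. Acetalisation of the carboxyl group competes with that of the hindered C9 hydroxyl, and the basic cleavage may not discriminate cleanly between the ester-type and ether-type THP acetals. The fallback protects O9 before the acid exists. Lactol 11 would be opened with propane-1,3-dithiol and BF3·OEt2 in CH2Cl2 at −30 °C to the hydroxy dithiane 2-{[(1R,2R,3R,5S)-3-(tert-butyldiphenylsilyloxy)-2-[3-(tert-butyldiphenylsilyloxy)octyl]-5-hydroxycyclopentyl]methyl}-1,3-dithiane F7. Dihydropyran with PPTS should then give its 9-O-tetrahydropyranyl ether F8, now without any competing carboxyl group. Alkylative hydrolysis of the dithiane (MeI, CaCO3, MeCN/H2O, 40 °C) should give the aldehyde 2-[(1R,2R,3R,5S)-3-(tert-butyldiphenylsilyloxy)-2-[3-(tert-butyldiphenylsilyloxy)octyl]-5-(tetrahydropyran-2-yloxy)cyclopentyl]acetaldehyde F9. Wittig reaction of F9 with ylide 13 (from 12 and KOtBu, THF, 0 °C) followed by acidification to pH 5 returns to acid 16.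

**Further compounds**

F1 | step 4 | (3aR,4R,5R,6aS)-4-allyl-5-(tert-butyldiphenylsilyloxy)-2-ethoxyhexahydro-2H-cyclopenta[b]furan | C=CC[C@H]1[C@H](O[Si](c3ccccc3)(c3ccccc3)C(C)(C)C)C[C@@H]2OC(OCC)C[C@H]12
F2 | step 4 | 3-[(3aR,4R,5R,6aS)-5-(tert-butyldiphenylsilyloxy)-2-ethoxyhexahydro-2H-cyclopenta[b]furan-4-yl]propan-1-ol | OCCC[C@H]1[C@H](O[Si](c3ccccc3)(c3ccccc3)C(C)(C)C)C[C@@H]2OC(OCC)C[C@H]12
F3 | step 4 | 3-[(3aR,4R,5R,6aS)-5-(tert-butyldiphenylsilyloxy)-2-ethoxyhexahydro-2H-cyclopenta[b]furan-4-yl]propanal | O=CCC[C@H]1[C@H](O[Si](c3ccccc3)(c3ccccc3)C(C)(C)C)C[C@@H]2OC(OCC)C[C@H]12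
F4 | step 12 | allyl (5Z)-9α-(allyloxycarbonyloxy)-11α,15-bis(tert-butyldiphenylsilyloxy)prost-5-enoate | CCCCCC(O[Si](c2ccccc2)(c2ccccc2)C(C)(C)C)CC[C@H]1[C@H](O[Si](c2ccccc2)(c2ccccc2)C(C)(C)C)C[C@H](OC(=O)OCC=C)[C@@H]1C/C=C\CCCC(=O)OCC=C
F5 | step 12 | allyl (5Z)-9α-(allyloxycarbonyloxy)-11α,15-dihydroxyprost-5-enoate | CCCCCC(O)CC[C@H]1[C@H](O)C[C@H](OC(=O)OCC=C)[C@@H]1C/C=C\CCCC(=O)OCC=C
F6 | step 12 | allyl (5Z)-9α-(allyloxycarbonyloxy)-11,15-dioxoprost-5-enoate | CCCCCC(=O)CC[C@H]1C(=O)C[C@H](OC(=O)OCC=C)[C@@H]1C/C=C\CCCC(=O)OCC=C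
F7 | step 9 | 2-{[(1R,2R,3R,5S)-3-(tert-butyldiphenylsilyloxy)-2-[3-(tert-butyldiphenylsilyloxy)octyl]-5-hydroxycyclopentyl]methyl}-1,3-dithiane | CCCCCC(O[Si](c2ccccc2)(c2ccccc2)C(C)(C)C)CC[C@H]1[C@H](O[Si](c2ccccc2)(c2ccccc2)C(C)(C)C)C[C@H](O)[C@@H]1CC1SCCCS1
F8 | step 9 | 9-O-tetrahydropyranyl ether of F7 | CCCCCC(O[Si](c2ccccc2)(c2ccccc2)C(C)(C)C)CC[C@H]1[C@H](O[Si](c2ccccc2)(c2ccccc2)C(C)(C)C)C[C@H](OC2CCCCO2)[C@@H]1CC1SCCCS1
F9 | step 9 | 2-[(1R,2R,3R,5S)-3-(tert-butyldiphenylsilyloxy)-2-[3-(tert-butyldiphenylsilyloxy)octyl]-5-(tetrahydropyran-2-yloxy)cyclopentyl]acetaldehyde | CCCCCC(O[Si](c2ccccc2)(c2ccccc2)C(C)(C)C)CC[C@H]1[C@H](O[Si](c2ccccc2)(c2ccccc2)C(C)(C)C)C[C@H](OC2CCCCO2)[C@@H]1CC=O
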